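**Retrosynthetic overview**

1. Side chain last: the threo-(7''R,8''R) arylglycerol ether is built on the ring A phenol of 4'-O-benzyl-(−)-olivil 14 by etherification with a chloroacetyl Evans imide, boron syn-aldol with O-benzylvanillin, LiBH4 cleavage and one final double hydrogenolysis.
2. The oxolane is the only ring formed: 14 comes from the acyclic carinol-type triol 12 by dehydrogenation of the ring A phenol to a para-quinone methide and 5-exo capture by the C9' hydroxyl (C7–O bond, C7 set trans to C8), the step presumed to turn carinol into olivil in the plant.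
3. Triol 12 comes from LiAlH4 reduction of a doubly benzylated (S)-malic acid dioxolanone.
4. C8 and C8' come from two alkylations of (S)-malate with one benzyl bromide (Frater–Seebach, then Seebach dioxolanone alkylation with retention); a hydrogenolysis between them leaves ring A as the free phenol and ring B as the benzyl ether.

Assumption: compounds 1, 3, 8, 15 and 17 are taken as catalogue items; lignan numbering is used (ring A with C7–C9 is the oxolane aryl unit, ring B with C7'–C9' the benzyl unit, ring C with C7''–C9'' the side chain).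

**Route**

Step 1
Reactants: 1 4-(benzyloxy)-3-methoxybenzyl alcohol
Product: 2 4-(benzyloxy)-3-methoxybenzyl bromide
Conditions: PBr3 (0.4 equiv), Et2O, 0 °C, 1 h
Reagents that add atoms: phosphorus tribromide, BrP(Br)Br
Why: Bromination of an electron-rich benzylic alcohol through its phosphite ester (SN2 by bromide); no stereocentre is involved.

Step 2
Reactants: 3 diisopropyl (S)-malate; 2 4-(benzyloxy)-3-methoxybenzyl bromide
Product: 5 diisopropyl (2S,3R)-3-[4-(benzyloxy)-3-methoxybenzyl]-2-hydroxybutanedioate, via dilithium malate dianion 4 (not isolated)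
Conditions: LiN(SiMe3)2 (2.2 equiv), THF, −78 °C; then 2 (0.9 equiv), −78 → −10 °C, 16 h; aq NH4Cl
Reagents that add atoms: none
Why: Frater–Seebach alkylation, in which the chelated alkoxide-enolate is benzylated anti to the C2 carboxylate arm, so the existing (S) centre sets the new C3 centre (C8 of the target) as R (anti product, about 9:1, minor isomer removed by chromatography).

Step 3
Reactants: 5 diisopropyl (2S,3R)-3-[4-(benzyloxy)-3-methoxybenzyl]-2-hydroxybutanedioate
Product: 7 (2S,3R)-2-hydroxy-3-(4-hydroxy-3-methoxybenzyl)butanedioic acid, via dipotassium O-benzyl malate salt 6 (not isolated)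
Conditions: KOH (5 equiv), EtOH/H2O, 40 °C; then 10% Pd/C, H2 (1 atm), rt, same flask; filter; 2 M HCl to pH 2
Reagents that add atoms: potassium hydroxide, [K+].[OH-]
Why: Ester saponification followed in the same flask by Pd-catalysed hydrogenolysis of the aryl benzyl ether frees both acids and the ring A phenol, and carboxylate α-centres do not epimerise under these conditions.

Step 4
Reactants: 7 (2S,3R)-2-hydroxy-3-(4-hydroxy-3-methoxybenzyl)butanedioic acid; 8 pivalaldehyde
Product: 9 (2R)-2-[(2S,4S)-2-tert-butyl-5-oxo-1,3-dioxolan-4-yl]-3-(4-hydroxy-3-methoxyphenyl)propanoic acid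
Conditions: t-BuCHO (3 equiv), TsOH·H2O (cat.), H2SO4 (cat.), pentane/CH2Cl2, reflux, Dean–Stark; crystallise
Reagents that add atoms: none
Why: Seebach acetalisation of the α-hydroxy acid (self-regeneration of stereocentres) closes the five-membered dioxolanone under thermodynamic control, and the cis isomer with tert-butyl and side chain on the same face (new acetal centre S) predominates and is purified by crystallisation.

Step 5
Reactants: 9 (2R)-2-[(2S,4S)-2-tert-butyl-5-oxo-1,3-dioxolan-4-yl]-3-(4-hydroxy-3-methoxyphenyl)propanoic acid; 2 4-(benzyloxy)-3-methoxybenzyl bromide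
Product: 11 (2R)-2-[(2S,4S)-4-[4-(benzyloxy)-3-methoxybenzyl]-2-tert-butyl-5-oxo-1,3-dioxolan-4-yl]-3-(4-hydroxy-3-methoxyphenyl)propanoic acid, via trilithium dioxolanone enolate 10 (not isolated)
Conditions: LiN(SiMe3)2 (3.3 equiv), THF, −78 °C; then 2 (1.05 equiv), −78 → −40 °C; 1 M HCl
Reagents that add atoms: none
Why: Seebach dioxolanone enolate alkylation, in which the benzyl bromide enters on the face opposite the tert-butyl group and so replaces H with net retention to give the quaternary carbinol centre (C8' of the target), the lithium phenoxide and carboxylate being far poorer nucleophiles than the enolate at −78 °C.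

Step 6
Reactants: 11 (2R)-2-[(2S,4S)-4-[4-(benzyloxy)-3-methoxybenzyl]-2-tert-butyl-5-oxo-1,3-dioxolan-4-yl]-3-(4-hydroxy-3-methoxyphenyl)propanoic acid
Product: 12 (2S,3S)-2-[4-(benzyloxy)-3-methoxybenzyl]-3-(4-hydroxy-3-methoxybenzyl)butane-1,2,4-triol
Conditions: LiAlH4 (6 equiv), THF, 0 °C → reflux; aq KNaC4H4O6 work-up
Reagents that add atoms: none
Why: Hydride reduction of the dioxolanone carbonyl and the carboxylic acid gives the two primary alcohols and releases the tertiary alcohol (the acetal carbon leaves as neopentyl alcohol) without touching either stereocentre.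

Step 7
Reactants: 12 (2S,3S)-2-[4-(benzyloxy)-3-methoxybenzyl]-3-(4-hydroxy-3-methoxybenzyl)butane-1,2,4-triol
Product: 14 (3S,4R,5S)-3-[4-(benzyloxy)-3-methoxybenzyl]-5-(4-hydroxy-3-methoxyphenyl)-4-(hydroxymethyl)oxolan-3-ol (4'-O-benzyl-(−)-olivil), via para-quinone methide 13 (not isolated)
Conditions: DDQ (1.05 equiv), NaHCO3 (3 equiv, solid), CH2Cl2/1,4-dioxane (4:1), 0 °C, dark, 1 h
Reagents that add atoms: none
Why: DDQ dehydrogenation of the only free para-alkylphenol (ring A) gives quinone methide 13, which is captured 5-exo by the C9' hydroxyl (oxa-1,6-addition, the only hydroxyl able to close a five-membered ring), and the new C7 centre forms trans to the C8 hydroxymethyl group through the transition state with a pseudo-equatorial aryl group, while NaHCO3 keeps the medium non-acidic to suppress Friedel–Crafts closure to the cycloolivil skeleton.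

Step 8
Reactants: 14 4'-O-benzyl-(−)-olivil; 15 (S)-4-benzyl-3-(chloroacetyl)oxazolidin-2-one
Product: 16 (4S)-4-benzyl-3-{2-[4-[(2S,3R,4S)-4-[4-(benzyloxy)-3-methoxybenzyl]-4-hydroxy-3-(hydroxymethyl)oxolan-2-yl]-2-methoxyphenoxy]acetyl}oxazolidin-2-one
Conditions: K2CO3 (1.5 equiv), NaI (0.1 equiv), acetone, rt → 40 °C
Reagents that add atoms: none
Why: Williamson etherification in which the phenoxide, the only OH deprotonated by K2CO3, displaces the iodide-activated α-halide of the imide while the primary and tertiary alcohols stay untouched.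

Step 9
Reactants: 16 ring A aryloxyacetyl imide; 17 4-(benzyloxy)-3-methoxybenzaldehyde
Product: 19 (4S)-4-benzyl-3-[(2S,3R)-3-[4-(benzyloxy)-3-methoxyphenyl]-3-hydroxy-2-{4-[(2S,3R,4S)-4-[4-(benzyloxy)-3-methoxybenzyl]-4-hydroxy-3-(hydroxymethyl)oxolan-2-yl]-2-methoxyphenoxy}propanoyl]oxazolidin-2-one, via boron Z-enolate 18 (not isolated)
Conditions: Bu2BOTf (3.0 equiv), iPr2NEt (3.5 equiv), CH2Cl2, −78 → 0 °C; then 17 (1.5 equiv), −78 → 0 °C; pH 7 buffer, MeOH, 30% H2O2, 0 °C
Reagents that add atoms: none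
Why: Evans syn-aldol of a glycolate-type imide, in which the Z boron enolate adds through a Zimmerman–Traxler chair on the face left open by the (S)-benzyl auxiliary and sets both side-chain centres (2S,3R in the imide, which become 8''R and 7''R, threo, after reduction), the excess Bu2BOTf masking the primary alcohol as a borinate in the flask.

Step 10
Reactants: 19 syn-aldol adduct
Product: 20 (1R,2R)-1-[4-(benzyloxy)-3-methoxyphenyl]-2-{4-[(2S,3R,4S)-4-[4-(benzyloxy)-3-methoxybenzyl]-4-hydroxy-3-(hydroxymethyl)oxolan-2-yl]-2-methoxyphenoxy}propane-1,3-diol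
Conditions: LiBH4 (4 equiv), THF/MeOH (20:1), 0 °C
Reagents that add atoms: none
Why: Reductive cleavage of the N-acyloxazolidinone by LiBH4 gives the primary alcohol and releases the auxiliary under conditions too mild for retro-aldol or epimerisation.

Step 11
Reactants: 20 di-O-benzyl target
Product: 21 (1R,2R)-1-(4-hydroxy-3-methoxyphenyl)-2-{4-[(2S,3R,4S)-4-hydroxy-4-(4-hydroxy-3-methoxybenzyl)-3-(hydroxymethyl)oxolan-2-yl]-2-methoxyphenoxy}propane-1,3-diol (target, CNP0391650.2)
Conditions: H2 (1 atm), 10% Pd/C, EtOAc/EtOH, rt, stopped at full conversion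
Reagents that add atoms: none
Why: Pd-catalysed hydrogenolysis cleaves the two aryl benzyl ethers much faster than the benzylic alcohol or the benzylic ring ether under neutral conditions, so no stereocentre is disturbed.

**Compound list**

1 | 4-(benzyloxy)-3-methoxybenzyl alcohol | COc1cc(CO)ccc1OCc1ccccc1 | starting material
2 | 4-(benzyloxy)-3-methoxybenzyl bromide | COc1cc(CBr)ccc1OCc1ccccc1 | intermediate
3 | diisopropyl (S)-malate | CC(C)OC(=O)C[C@H](O)C(=O)OC(C)C | starting material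
4 | dilithium alkoxide-enolate of diisopropyl (S)-malate | [Li+].[Li+].CC(C)OC(=O)[C@@H]([O-])C=C([O-])OC(C)C | intermediate
5 | diisopropyl (2S,3R)-3-[4-(benzyloxy)-3-methoxybenzyl]-2-hydroxybutanedioate | O[C@H](C(=O)OC(C)C)[C@H](C(=O)OC(C)C)Cc1ccc(OCc2ccccc2)c(OC)c1 | intermediate
6 | dipotassium (2S,3R)-3-[4-(benzyloxy)-3-methoxybenzyl]-2-hydroxybutanedioate | [K+].[K+].O[C@H](C(=O)[O-])[C@H](C(=O)[O-])Cc1ccc(OCc2ccccc2)c(OC)c1 | intermediate
7 | (2S,3R)-2-hydroxy-3-(4-hydroxy-3-methoxybenzyl)butanedioic acid | O[C@H](C(=O)O)[C@H](C(=O)O)Cc1ccc(O)c(OC)c1 | intermediate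
8 | pivalaldehyde | CC(C)(C)C=O | starting material
9 | (2R)-2-[(2S,4S)-2-tert-butyl-5-oxo-1,3-dioxolan-4-yl]-3-(4-hydroxy-3-methoxyphenyl)propanoic acid (tert-butyl and side chain cis) | CC(C)(C)[C@H]1O[C@@H]([C@@H](Cc2ccc(O)c(OC)c2)C(=O)O)C(=O)O1 | intermediate
10 | trilithium salt of 9 (phenoxide, carboxylate, dioxolanone enolate) | [Li+].[Li+].[Li+].CC(C)(C)[C@H]1OC([C@@H](Cc2ccc([O-])c(OC)c2)C([O-])=O)=C([O-])O1 | intermediate
11 | (2R)-2-[(2S,4S)-4-[4-(benzyloxy)-3-methoxybenzyl]-2-tert-butyl-5-oxo-1,3-dioxolan-4-yl]-3-(4-hydroxy-3-methoxyphenyl)propanoic acid | CC(C)(C)[C@H]1O[C@@](Cc2ccc(OCc3ccccc3)c(OC)c2)([C@@H](Cc2ccc(O)c(OC)c2)C(=O)O)C(=O)O1 | intermediate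
12 | (2S,3S)-2-[4-(benzyloxy)-3-methoxybenzyl]-3-(4-hydroxy-3-methoxybenzyl)butane-1,2,4-triol (4'-O-benzylcarinol) | COc1cc(C[C@@](O)(CO)[C@H](CO)Cc2ccc(O)c(OC)c2)ccc1OCc1ccccc1 | intermediate
13 | 4-{(2S,3S)-3-[4-(benzyloxy)-3-methoxybenzyl]-3,4-dihydroxy-2-(hydroxymethyl)butylidene}-2-methoxycyclohexa-2,5-dien-1-one (alkene geometry not defined) | COC1=CC(=C[C@@H](CO)[C@](O)(CO)Cc2ccc(OCc3ccccc3)c(OC)c2)C=CC1=O | intermediate
14 | (3S,4R,5S)-3-[4-(benzyloxy)-3-methoxybenzyl]-5-(4-hydroxy-3-methoxyphenyl)-4-(hydroxymethyl)oxolan-3-ol (4'-O-benzyl-(−)-olivil) | COc1cc(C[C@@]2(O)CO[C@H](c3ccc(O)c(OC)c3)[C@H]2CO)ccc1OCc1ccccc1 | intermediate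
15 | (S)-4-benzyl-3-(chloroacetyl)oxazolidin-2-one | O=C(CCl)N1[C@@H](Cc2ccccc2)COC1=O | starting material
16 | (4S)-4-benzyl-3-{2-[4-[(2S,3R,4S)-4-[4-(benzyloxy)-3-methoxybenzyl]-4-hydroxy-3-(hydroxymethyl)oxolan-2-yl]-2-methoxyphenoxy]acetyl}oxazolidin-2-one | COc1cc(C[C@@]2(O)CO[C@H](c3ccc(OCC(=O)N4[C@@H](Cc5ccccc5)COC4=O)c(OC)c3)[C@H]2CO)ccc1OCc1ccccc1 | intermediate
17 | 4-(benzyloxy)-3-methoxybenzaldehyde | COc1cc(C=O)ccc1OCc1ccccc1 | starting material
18 | Z dibutylboron enolate of 16 with the primary alcohol as its dibutylborinate | COc1cc(C[C@@]2(O)CO[C@H](c3ccc(O/C=C(\OB(CCCC)CCCC)N4[C@@H](Cc5ccccc5)COC4=O)c(OC)c3)[C@H]2COB(CCCC)CCCC)ccc1OCc1ccccc1 | intermediate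
19 | (4S)-4-benzyl-3-[(2S,3R)-3-[4-(benzyloxy)-3-methoxyphenyl]-3-hydroxy-2-{4-[(2S,3R,4S)-4-[4-(benzyloxy)-3-methoxybenzyl]-4-hydroxy-3-(hydroxymethyl)oxolan-2-yl]-2-methoxyphenoxy}propanoyl]oxazolidin-2-one | COc1cc(C[C@@]2(O)CO[C@H](c3ccc(O[C@H](C(=O)N4[C@@H](Cc5ccccc5)COC4=O)[C@H](O)c4ccc(OCc5ccccc5)c(OC)c4)c(OC)c3)[C@H]2CO)ccc1OCc1ccccc1 | intermediate
20 | (1R,2R)-1-[4-(benzyloxy)-3-methoxyphenyl]-2-{4-[(2S,3R,4S)-4-[4-(benzyloxy)-3-methoxybenzyl]-4-hydroxy-3-(hydroxymethyl)oxolan-2-yl]-2-methoxyphenoxy}propane-1,3-diol | COc1cc(C[C@@]2(O)CO[C@H](c3ccc(O[C@H](CO)[C@H](O)c4ccc(OCc5ccccc5)c(OC)c4)c(OC)c3)[C@H]2CO)ccc1OCc1ccccc1 | intermediate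
21 | (1R,2R)-1-(4-hydroxy-3-methoxyphenyl)-2-{4-[(2S,3R,4S)-4-hydroxy-4-(4-hydroxy-3-methoxybenzyl)-3-(hydroxymethyl)oxolan-2-yl]-2-methoxyphenoxy}propane-1,3-diol | COc1cc(C[C@@]2(O)CO[C@H](c3ccc(O[C@H](CO)[C@H](O)c4ccc(O)c(OC)c4)c(OC)c3)[C@H]2CO)ccc1O | target

**Step count and risks**

Total steps: 11. Longest linear sequence: 11 (steps 1 to 11; bromide 2 from step 1 is used in steps 2 and 5).

Most likely to fail, first: step 7 (oxidative quinone methide cyclisation). The product still carries a free phenol and a benzylic C–H and can be over-oxidised, the C7 epimer may form alongside, and any acid drives Friedel–Crafts closure onto ring B. The fallback sets out from 12 and separates oxidation from ring closure. The DDQ dehydrogenation is run in CH2Cl2/MeOH so that methanol takes up the quinone methide and gives the isolable benzylic ether (2S,3R)-2-[4-(benzyloxy)-3-methoxybenzyl]-3-[(4-hydroxy-3-methoxyphenyl)(methoxy)methyl]butane-1,2,4-triol F1 as both C7 epimers. F1 is then treated with catalytic camphorsulfonic acid in CH2Cl2 at 0 °C, which regenerates the quinone methide by loss of methanol and closes the oxolane under thermodynamic control, coming back to the route at 14.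

Second: step 5 (enolate benzylation in the presence of a lithium phenoxide and carboxylate). The trianion may be poorly soluble, and O-benzylation of ring A would destroy the differentiation of the two phenols. The fallback sets out from 9 and masks both acidic groups. Allyl bromide and K2CO3 in DMF give prop-2-en-1-yl (2R)-2-[(2S,4S)-2-tert-butyl-5-oxo-1,3-dioxolan-4-yl]-3-[3-methoxy-4-(prop-2-en-1-yloxy)phenyl]propanoate F2. Its dioxolanone enolate (LiN(SiMe3)2, 1.05 equiv, THF, −78 °C) is benzylated with 2 to give prop-2-en-1-yl (2R)-2-[(2S,4S)-4-[4-(benzyloxy)-3-methoxybenzyl]-2-tert-butyl-5-oxo-1,3-dioxolan-4-yl]-3-[3-methoxy-4-(prop-2-en-1-yloxy)phenyl]propanoate F3. Pd(PPh3)4 and morpholine in THF then remove both allyl groups, coming back to the route at 11.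

Third: step 9 (boron aldol on a substrate with a free primary and a free tertiary alcohol). The masking by excess Bu2BOTf may be incomplete and erode conversion or selectivity. The fallback sets out from 16 and silylates both alcohols with TESOTf and 2,6-lutidine in CH2Cl2 to give (4S)-4-benzyl-3-{2-[4-[(2S,3R,4S)-4-[4-(benzyloxy)-3-methoxybenzyl]-4-(triethylsilyloxy)-3-[(triethylsilyloxy)methyl]oxolan-2-yl]-2-methoxyphenoxy]acetyl}oxazolidin-2-one F4. The standard Evans aldol (Bu2BOTf 1.2 equiv, iPr2NEt, then 17) gives the bis-silyl aldol adduct (4S)-4-benzyl-3-[(2S,3R)-3-[4-(benzyloxy)-3-methoxyphenyl]-3-hydroxy-2-{4-[(2S,3R,4S)-4-[4-(benzyloxy)-3-methoxybenzyl]-4-(triethylsilyloxy)-3-[(triethylsilyloxy)methyl]oxolan-2-yl]-2-methoxyphenoxy}propanoyl]oxazolidin-2-one F5. HF·pyridine in THF/pyridine at 0 °C removes the silyl groups, coming back to the route at 19.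

**Further compounds**

F1 | step 7 | (2S,3R)-2-[4-(benzyloxy)-3-methoxybenzyl]-3-[(4-hydroxy-3-methoxyphenyl)(methoxy)methyl]butane-1,2,4-triol (both C7 epimers) | COc1cc(C[C@@](O)(CO)[C@H](CO)C(OC)c2ccc(O)c(OC)c2)ccc1OCc1ccccc1
F2 | step 5 | prop-2-en-1-yl (2R)-2-[(2S,4S)-2-tert-butyl-5-oxo-1,3-dioxolan-4-yl]-3-[3-methoxy-4-(prop-2-en-1-yloxy)phenyl]propanoate | CC(C)(C)[C@H]1O[C@@H]([C@@H](Cc2ccc(OCC=C)c(OC)c2)C(=O)OCC=C)C(=O)O1
F3 | step 5 | prop-2-en-1-yl (2R)-2-[(2S,4S)-4-[4-(benzyloxy)-3-methoxybenzyl]-2-tert-butyl-5-oxo-1,3-dioxolan-4-yl]-3-[3-methoxy-4-(prop-2-en-1-yloxy)phenyl]propanoate | CC(C)(C)[C@H]1O[C@@](Cc2ccc(OCc3ccccc3)c(OC)c2)([C@@H](Cc2ccc(OCC=C)c(OC)c2)C(=O)OCC=C)C(=O)O1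
F4 | step 9 | bis(triethylsilyl) ether of 16 (primary and tertiary alcohols silylated) | COc1cc(C[C@@]2(O[Si](CC)(CC)CC)CO[C@H](c3ccc(OCC(=O)N4[C@@H](Cc5ccccc5)COC4=O)c(OC)c3)[C@H]2CO[Si](CC)(CC)CC)ccc1OCc1ccccc1
F5 | step 9 | bis(triethylsilyl) ether of 19 (primary and tertiary alcohols silylated) | COc1cc(C[C@@]2(O[Si](CC)(CC)CC)CO[C@H](c3ccc(O[C@H](C(=O)N4[C@@H](Cc5ccccc5)COC4=O)[C@H](O)c4ccc(OCc5ccccc5)c(OC)c4)c(OC)c3)[C@H]2CO[Si](CC)(CC)CC)ccc1OCc1ccccc1
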